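**Retrosynthetic overview**
1. Last C–O bond: Yamaguchi esterification of the C6-OH of epoxy-germacrenol 22 with TBS-protected vanillic acid 28 (from catechol), then one global desilylation.
2. The oxirane (second ring) is made last on the carbocycle, by OH-directed epoxidation of the 4,5-alkene of dienol 21.
3. The ten-membered carbocycle (first ring) is closed at C2–C3 by intramolecular alkylation of a C3 sulfonyl carbanion with the C2 allylic chloride (19 → 20); the sulfone is then removed with Pd/LiBHEt3.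
4. The open chain comes from a C5–C6 Nozaki–Hiyama–Kishi union of aldehyde 10 (C6–C10, C1, C2) with iodo-sulfone 15 (C3–C5, from propargyl alcohol).
5. In 10, C7 comes from an organocatalytic hydroxymethylation of isovaleraldehyde; C8 and the 1(10)-E alkene come from a chelation-controlled vinylogous Mukaiyama aldol.

Assumption: germacrane numbering is used for the ring (C1=C10 alkene with C14 methyl on C10; C4–C5 epoxide with C15 methyl on C4; C6 ester; C7 isopropyl; C8 OH); the target is the (1(10)E,4R,5R,6S,7R,8R) isomer.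

**Route**

Step 1
Reactants: 1 3-methylbutanal; 2 formaldehyde
Product: 3 (2S)-2-(hydroxymethyl)-3-methylbutanal
Conditions: 37% aq. HCHO, (R)-α,α-diphenylprolinol TMS ether (10 mol%), pH 7 phosphate buffer, toluene, rt; crude product used directly
Reagents that add atoms: none
Why: Enamine-catalysed α-hydroxymethylation (crossed aldol with the Jørgensen–Hayashi catalyst) in which formaldehyde attacks the E-enamine on the face remote from the CPh2OTMS group, so the (R)-catalyst sets C7 as (S) in 3 (7R in the target).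

Step 2
Reactants: 3 (2S)-2-(hydroxymethyl)-3-methylbutanal
Product: 4 (2S)-3-methyl-2-{[(triethylsilyl)oxy]methyl}butanal
Conditions: TESCl, imidazole, CH2Cl2, 0 °C
Reagents that add atoms: chlorotriethylsilane CC[Si](Cl)(CC)CC
Why: Silylation of the primary alcohol under weakly basic conditions (the lactol dimer of 3 reverts to monomer as it is trapped) leaves the α-stereocentre intact and installs a primary TES ether that can later be oxidised directly.

Step 3
Reactants: 5 methyl 3-methylbut-2-enoate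
Product: 7 [(1-methoxy-3-methylbuta-1,3-dien-1-yl)oxy]trimethylsilane, via lithium dienolate 6 (not isolated)
Conditions: LDA, THF, −78 °C; then TMSCl, −78 °C → rt
Reagents that add atoms: chlorotrimethylsilane C[Si](C)(C)Cl; lithium diisopropylamide [Li+].CC(C)[N-]C(C)C (Li of 6 only)
Why: Kinetic γ-deprotonation of the senecioate and O-silylation of the dienolate give the silyl dienol ether that serves as a γ-nucleophile.

Step 4
Reactants: 4 (2S)-3-methyl-2-{[(triethylsilyl)oxy]methyl}butanal; 7 [(1-methoxy-3-methylbuta-1,3-dien-1-yl)oxy]trimethylsilane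
Product: 8 methyl (2E,5R,6S)-5-hydroxy-3,7-dimethyl-6-{[(triethylsilyl)oxy]methyl}oct-2-enoate
Conditions: Me2AlCl (2.5 equiv), CH2Cl2, −78 °C; aq. Rochelle salt, then dilute citric acid
Reagents that add atoms: none
Why: Chelation-controlled vinylogous Mukaiyama aldol in which the γ-CH2 of the dienolate attacks the aldehyde (held in an Al chelate with the β-silyloxy oxygen) on the face anti to the isopropyl group, the same face the Felkin–Anh model with iPr as the large group predicts, giving the 7,8-anti relation (8R) and, through the s-trans diene, the (E)-enoate that becomes the 1(10)-alkene.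

Step 5
Reactants: 8 methyl (2E,5R,6S)-5-hydroxy-3,7-dimethyl-6-{[(triethylsilyl)oxy]methyl}oct-2-enoate
Product: 9 methyl (2E,5R,6S)-5-[(tert-butyldimethylsilyl)oxy]-3,7-dimethyl-6-{[(triethylsilyl)oxy]methyl}oct-2-enoate
Conditions: TBSOTf, 2,6-lutidine, CH2Cl2, −78 → 0 °C
Reagents that add atoms: tert-butyldimethylsilyl triflate CC(C)(C)[Si](C)(C)OS(=O)(=O)C(F)(F)F
Why: Silyl triflate silylation of the hindered secondary C8 alcohol installs the TBS ether that is carried to the last step, with no stereocentre affected.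

Step 6
Reactants: 9 methyl (2E,5R,6S)-5-[(tert-butyldimethylsilyl)oxy]-3,7-dimethyl-6-{[(triethylsilyl)oxy]methyl}oct-2-enoate
Product: 10 methyl (2E,5R,6R)-5-[(tert-butyldimethylsilyl)oxy]-6-formyl-3,7-dimethyloct-2-enoate
Conditions: (COCl)2, DMSO, CH2Cl2, −78 → −30 °C; then i-Pr2NEt, −78 → 0 °C
Reagents that add atoms: none
Why: Swern oxidation cleaves and oxidises the primary TES ether directly (chlorodimethylsulfonium attacks the unhindered silyl ether) while the secondary TBS ether and the enoate are inert, and Hünig's base at low temperature avoids epimerising C7.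

Step 7
Reactants: 11 prop-2-yn-1-ol
Product: 13 (2E)-3-iodo-2-methylprop-2-en-1-ol, via alkenylalane 12 (not isolated)
Conditions: AlMe3 (3 equiv), Cp2ZrCl2 (25 mol%), CH2Cl2, 0 °C → rt; then I2, THF, −30 → 0 °C; aq. K2CO3
Reagents that add atoms: trimethylaluminium C[Al](C)C; iodine II
Why: Negishi zirconium-catalysed carboalumination (syn addition of Me–Al, methyl on the internal carbon) followed by iodinolysis with retention gives only the (E)-iodide, which fixes the 4,5-alkene geometry and hence the trans-epoxide.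

Step 8
Reactants: 13 (2E)-3-iodo-2-methylprop-2-en-1-ol
Product: 14 (1E)-3-bromo-1-iodo-2-methylprop-1-ene
Conditions: CBr4, PPh3, CH2Cl2, 0 °C
Reagents that add atoms: carbon tetrabromide BrC(Br)(Br)Br
Why: Appel bromination of the primary allylic alcohol under neutral conditions proceeds without allylic transposition and keeps the E-alkene.

Step 9
Reactants: 14 (1E)-3-bromo-1-iodo-2-methylprop-1-ene
Product: 15 {[(2E)-3-iodo-2-methylprop-2-en-1-yl]sulfonyl}benzene
Conditions: PhSO2Na, DMF, rt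
Reagents that add atoms: sodium benzenesulfinate [Na+].[O-]S(=O)c1ccccc1
Why: SN2 S-alkylation of the sulfinate by the primary allylic bromide gives the allyl sulfone that will later stabilise the C3 carbanion.

Step 10
Reactants: 10 methyl (2E,5R,6R)-5-[(tert-butyldimethylsilyl)oxy]-6-formyl-3,7-dimethyloct-2-enoate; 15 {[(2E)-3-iodo-2-methylprop-2-en-1-yl]sulfonyl}benzene
Product: 16 methyl (2E,5R,6S,7R,8E)-5-[(tert-butyldimethylsilyl)oxy]-7-hydroxy-3,9-dimethyl-10-(phenylsulfonyl)-6-(propan-2-yl)deca-2,8-dienoate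
Conditions: CrCl2 (4 equiv), NiCl2 (2 mol%), DMSO/THF, rt
Reagents that add atoms: none
Why: Nozaki–Hiyama–Kishi coupling (alkenylchromium formed with retention of geometry; ester, sulfone and silyl ether tolerated) adds to the α-branched aldehyde in the Felkin–Anh sense (anti to the C8 chain), reinforced by 1,3-anti induction from the β-OTBS group, setting germacrane C6 as R in 16 (6S once the epoxide is present).

Step 11
Reactants: 16 methyl (2E,5R,6S,7R,8E)-5-[(tert-butyldimethylsilyl)oxy]-7-hydroxy-3,9-dimethyl-10-(phenylsulfonyl)-6-(propan-2-yl)deca-2,8-dienoate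
Product: 17 (2E,5R,6S,7R,8E)-5-[(tert-butyldimethylsilyl)oxy]-3,9-dimethyl-10-(phenylsulfonyl)-6-(propan-2-yl)deca-2,8-diene-1,7-diol
Conditions: DIBAL-H (4 equiv), CH2Cl2, −78 °C; aq. Rochelle salt
Reagents that add atoms: none
Why: DIBAL-H 1,2-reduction of the enoate to the primary allylic alcohol leaves the sulfone, the silyl ether and all stereocentres untouched.

Step 12
Reactants: 17 (2E,5R,6S,7R,8E)-5-[(tert-butyldimethylsilyl)oxy]-3,9-dimethyl-10-(phenylsulfonyl)-6-(propan-2-yl)deca-2,8-diene-1,7-diol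
Product: 19 (2E,4R,5S,6R,8E)-6-[(tert-butyldimethylsilyl)oxy]-10-chloro-2,8-dimethyl-1-(phenylsulfonyl)-5-(propan-2-yl)deca-2,8-dien-4-ol, via allylic mesylate 18 (not isolated)
Conditions: MsCl (1.1 equiv), 2,4,6-collidine, LiCl, DMF, 0 °C
Reagents that add atoms: lithium chloride [Li+].[Cl-]; methanesulfonyl chloride CS(=O)(=O)Cl (in 18 only)
Why: Collington–Meyers chlorination in which the unhindered primary allylic OH is mesylated much faster than the hindered secondary C6-OH and chloride displaces the mesylate by SN2 without transposition.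

Step 13
Reactants: 19 (2E,4R,5S,6R,8E)-6-[(tert-butyldimethylsilyl)oxy]-10-chloro-2,8-dimethyl-1-(phenylsulfonyl)-5-(propan-2-yl)deca-2,8-dien-4-ol
Product: 20 (1R,2E,6E,9R,10S)-9-[(tert-butyldimethylsilyl)oxy]-3,7-dimethyl-4-(phenylsulfonyl)-10-(propan-2-yl)cyclodeca-2,6-dien-1-ol (mixture of sulfone epimers at ring C4 = germacrane C3)
Conditions: LiHMDS (2.2 equiv), THF, −78 → 0 °C, syringe-pump addition, 2 mM
Reagents that add atoms: none
Why: Intramolecular SN2 alkylation of the α-sulfonyl allyl carbanion (C3) by the primary allylic chloride (C2) under high dilution closes the ten-membered ring (a classical germacrane closure), with C6 carried as its alkoxide so that the allyl anion cannot expel the C6 oxygen and the new C3 centre removed in the next step.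

Step 14
Reactants: 20 (1R,2E,6E,9R,10S)-9-[(tert-butyldimethylsilyl)oxy]-3,7-dimethyl-4-(phenylsulfonyl)-10-(propan-2-yl)cyclodeca-2,6-dien-1-ol
Product: 21 (1R,2E,6E,9R,10S)-9-[(tert-butyldimethylsilyl)oxy]-3,7-dimethyl-10-(propan-2-yl)cyclodeca-2,6-dien-1-ol
Conditions: PdCl2(dppp) (10 mol%), LiBHEt3 (4 equiv), THF, 0 °C; work-up and chromatography kept neutral and below 25 °C
Reagents that add atoms: none
Why: Palladium-catalysed hydride desulfonylation of the allylic sulfone (π-allylpalladium reduced by LiBHEt3) delivers hydride to C3, the terminus remote from the C6 alkoxide, so the (E)-4,5-alkene is regenerated in place.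

Step 15
Reactants: 21 (1R,2E,6E,9R,10S)-9-[(tert-butyldimethylsilyl)oxy]-3,7-dimethyl-10-(propan-2-yl)cyclodeca-2,6-dien-1-ol
Product: 22 (4R,5R,6S,7S,8R)-8-[(tert-butyldimethylsilyl)oxy]-4,5-epoxygermacr-1(10)E-en-6-ol
Conditions: VO(acac)2 (5 mol%), t-BuOOH (1.2 equiv), CH2Cl2, 0 °C
Reagents that add atoms: tert-butyl hydroperoxide CC(C)(C)OO
Why: Hydroxyl-directed vanadium-catalysed epoxidation (Sharpless–Michaelson) touches only the allylic 4,5-alkene, and with H6 eclipsing the C15 methyl (A1,3 strain) the peroxide is delivered to the exposed outer face syn to the OH, giving the threo (4R,5R) trans-epoxide.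

Step 16
Reactants: 23 benzene-1,2-diol
Product: 24 2-methoxyphenol
Conditions: MeI (1.0 equiv), K2CO3, acetone, reflux; distillation
Reagents that add atoms: iodomethane CI
Why: Williamson mono-O-methylation of catechol with one equivalent of MeI, the product being separated from catechol and veratrole by distillation.

Step 17
Reactants: 24 2-methoxyphenol
Product: 25 4-bromo-2-methoxyphenol
Conditions: NBS, MeCN, 0 °C
Reagents that add atoms: N-bromosuccinimide O=C1CCC(=O)N1Br
Why: Electrophilic aromatic bromination occurs para to the strongly activating free hydroxyl group.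

Step 18
Reactants: 25 4-bromo-2-methoxyphenol
Product: 26 (4-bromo-2-methoxyphenoxy)(tert-butyl)dimethylsilane
Conditions: TBSCl, imidazole, DMF, rt
Reagents that add atoms: tert-butyldimethylsilyl chloride CC(C)(C)[Si](C)(C)Cl
Why: Silylation masks the phenol so that the aryllithium and the later acylation are compatible.

Step 19
Reactants: 26 (4-bromo-2-methoxyphenoxy)(tert-butyl)dimethylsilane
Product: 28 4-[(tert-butyldimethylsilyl)oxy]-3-methoxybenzoic acid, via aryllithium 27 (not isolated)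
Conditions: n-BuLi, THF, −78 °C; then CO2; aq. HCl to pH 4 at 0 °C
Reagents that add atoms: carbon dioxide O=C=O; n-butyllithium [Li]CCCC (Li of 27 only)
Why: Bromine–lithium exchange followed by carboxylation of the aryllithium gives the protected vanillic acid, the aryl silyl ether surviving a cold mildly acidic work-up.

Step 20
Reactants: 22 (4R,5R,6S,7S,8R)-8-[(tert-butyldimethylsilyl)oxy]-4,5-epoxygermacr-1(10)E-en-6-ol; 28 4-[(tert-butyldimethylsilyl)oxy]-3-methoxybenzoic acid
Product: 30 (4R,5R,6S,7S,8R)-8-[(tert-butyldimethylsilyl)oxy]-4,5-epoxygermacr-1(10)E-en-6-yl 4-[(tert-butyldimethylsilyl)oxy]-3-methoxybenzoate, via mixed anhydride 29 (not isolated)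
Conditions: 2,4,6-Cl3C6H2COCl, Et3N, THF, rt; then 22, DMAP, toluene, 40 °C
Reagents that add atoms: 2,4,6-trichlorobenzoyl chloride O=C(Cl)c1c(Cl)cc(Cl)cc1Cl (in 29 only; none in 30)
Why: Yamaguchi esterification in which DMAP attacks the mixed anhydride at the less hindered vanilloyl carbonyl and the acylpyridinium acylates the hindered C6-OH with retention at C6, the epoxide and silyl ethers being stable to these basic conditions.

Step 21
Reactants: 30 (4R,5R,6S,7S,8R)-8-[(tert-butyldimethylsilyl)oxy]-4,5-epoxygermacr-1(10)E-en-6-yl 4-[(tert-butyldimethylsilyl)oxy]-3-methoxybenzoate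
Product: 31 (1(10)E,4R,5R,6S,7R,8R)-4,5-epoxy-8-hydroxygermacr-1(10)-en-6-yl 4-hydroxy-3-methoxybenzoate (CNP0285693.1)
Conditions: TBAF, AcOH (1:1), THF, 0 °C → rt
Reagents that add atoms: none
Why: Fluoride-mediated cleavage of both Si–O bonds (aryl and C8 TBS ethers) under acetic acid buffering leaves the epoxide, the ester and the alkene intact and suppresses 1,3-acyl migration.

**Compound list**
1 | 3-methylbutanal (isovaleraldehyde) | CC(C)CC=O | starting material
2 | formaldehyde (37% aqueous) | C=O | starting material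
3 | (2S)-2-(hydroxymethyl)-3-methylbutanal | O=C[C@H](CO)C(C)C | intermediate
4 | (2S)-3-methyl-2-{[(triethylsilyl)oxy]methyl}butanal | O=C[C@H](CO[Si](CC)(CC)CC)C(C)C | intermediate
5 | methyl 3-methylbut-2-enoate | COC(=O)C=C(C)C | starting material
6 | lithium 1-methoxy-3-methylbuta-1,3-dien-1-olate | [Li+].[O-]C(OC)=CC(C)=C | intermediate (not isolated)
7 | [(1-methoxy-3-methylbuta-1,3-dien-1-yl)oxy]trimethylsilane | COC(O[Si](C)(C)C)=CC(C)=C | intermediate
8 | methyl (2E,5R,6S)-5-hydroxy-3,7-dimethyl-6-{[(triethylsilyl)oxy]methyl}oct-2-enoate | COC(=O)/C=C(\C)C[C@@H](O)[C@H](CO[Si](CC)(CC)CC)C(C)C | intermediate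
9 | methyl (2E,5R,6S)-5-[(tert-butyldimethylsilyl)oxy]-3,7-dimethyl-6-{[(triethylsilyl)oxy]methyl}oct-2-enoate | COC(=O)/C=C(\C)C[C@@H](O[Si](C)(C)C(C)(C)C)[C@H](CO[Si](CC)(CC)CC)C(C)C | intermediate
10 | methyl (2E,5R,6R)-5-[(tert-butyldimethylsilyl)oxy]-6-formyl-3,7-dimethyloct-2-enoate | COC(=O)/C=C(\C)C[C@@H](O[Si](C)(C)C(C)(C)C)[C@H](C=O)C(C)C | intermediate
11 | prop-2-yn-1-ol (propargyl alcohol) | C#CCO | starting material
12 | dimethylaluminium (2E)-3-(dimethylalumanyl)-2-methylprop-2-en-1-olate | C[Al](C)/C=C(\C)CO[Al](C)C | intermediate (not isolated)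
13 | (2E)-3-iodo-2-methylprop-2-en-1-ol | I/C=C(\C)CO | intermediate
14 | (1E)-3-bromo-1-iodo-2-methylprop-1-ene | I/C=C(\C)CBr | intermediate
15 | {[(2E)-3-iodo-2-methylprop-2-en-1-yl]sulfonyl}benzene | I/C=C(\C)CS(=O)(=O)c1ccccc1 | intermediate
16 | methyl (2E,5R,6S,7R,8E)-5-[(tert-butyldimethylsilyl)oxy]-7-hydroxy-3,9-dimethyl-10-(phenylsulfonyl)-6-(propan-2-yl)deca-2,8-dienoate | COC(=O)/C=C(\C)C[C@@H](O[Si](C)(C)C(C)(C)C)[C@H]([C@H](O)/C=C(\C)CS(=O)(=O)c1ccccc1)C(C)C | intermediate
17 | (2E,5R,6S,7R,8E)-5-[(tert-butyldimethylsilyl)oxy]-3,9-dimethyl-10-(phenylsulfonyl)-6-(propan-2-yl)deca-2,8-diene-1,7-diol | OC/C=C(\C)C[C@@H](O[Si](C)(C)C(C)(C)C)[C@H]([C@H](O)/C=C(\C)CS(=O)(=O)c1ccccc1)C(C)C | intermediate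
18 | 1-O-methanesulfonate of 17 | CS(=O)(=O)OC/C=C(\C)C[C@@H](O[Si](C)(C)C(C)(C)C)[C@H]([C@H](O)/C=C(\C)CS(=O)(=O)c1ccccc1)C(C)C | intermediate (not isolated)
19 | (2E,4R,5S,6R,8E)-6-[(tert-butyldimethylsilyl)oxy]-10-chloro-2,8-dimethyl-1-(phenylsulfonyl)-5-(propan-2-yl)deca-2,8-dien-4-ol | ClC/C=C(\C)C[C@@H](O[Si](C)(C)C(C)(C)C)[C@H]([C@H](O)/C=C(\C)CS(=O)(=O)c1ccccc1)C(C)C | intermediate
20 | (1R,2E,6E,9R,10S)-9-[(tert-butyldimethylsilyl)oxy]-3,7-dimethyl-4-(phenylsulfonyl)-10-(propan-2-yl)cyclodeca-2,6-dien-1-ol (C4 epimers) | O=S(=O)(c1ccccc1)C2C/C=C(\C)C[C@@H](O[Si](C)(C)C(C)(C)C)[C@@H](C(C)C)[C@H](O)/C=C2\C | intermediate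
21 | (1R,2E,6E,9R,10S)-9-[(tert-butyldimethylsilyl)oxy]-3,7-dimethyl-10-(propan-2-yl)cyclodeca-2,6-dien-1-ol | C1C/C=C(\C)C[C@@H](O[Si](C)(C)C(C)(C)C)[C@@H](C(C)C)[C@H](O)/C=C1\C | intermediate
22 | (4R,5R,6S,7S,8R)-8-[(tert-butyldimethylsilyl)oxy]-4,5-epoxygermacr-1(10)E-en-6-ol | O[C@H]1[C@H](C(C)C)[C@H](O[Si](C)(C)C(C)(C)C)C/C(C)=C/CC[C@@]2(C)O[C@H]12 | intermediate
23 | benzene-1,2-diol (catechol) | Oc1ccccc1O | starting material
24 | 2-methoxyphenol | COc1ccccc1O | intermediate
25 | 4-bromo-2-methoxyphenol | COc1cc(Br)ccc1O | intermediate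
26 | (4-bromo-2-methoxyphenoxy)(tert-butyl)dimethylsilane | COc1cc(Br)ccc1O[Si](C)(C)C(C)(C)C | intermediate
27 | {4-[(tert-butyldimethylsilyl)oxy]-3-methoxyphenyl}lithium | COc1cc([Li])ccc1O[Si](C)(C)C(C)(C)C | intermediate (not isolated)
28 | 4-[(tert-butyldimethylsilyl)oxy]-3-methoxybenzoic acid | COc1cc(C(=O)O)ccc1O[Si](C)(C)C(C)(C)C | intermediate
29 | 4-[(tert-butyldimethylsilyl)oxy]-3-methoxybenzoic 2,4,6-trichlorobenzoic anhydride | COc1cc(C(=O)OC(=O)c2c(Cl)cc(Cl)cc2Cl)ccc1O[Si](C)(C)C(C)(C)C | intermediate (not isolated)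
30 | (4R,5R,6S,7S,8R)-8-[(tert-butyldimethylsilyl)oxy]-4,5-epoxygermacr-1(10)E-en-6-yl 4-[(tert-butyldimethylsilyl)oxy]-3-methoxybenzoate | COc1cc(C(=O)O[C@H]2[C@H](C(C)C)[C@H](O[Si](C)(C)C(C)(C)C)C/C(C)=C/CC[C@@]3(C)O[C@H]23)ccc1O[Si](C)(C)C(C)(C)C | intermediate
31 | (1(10)E,4R,5R,6S,7R,8R)-4,5-epoxy-8-hydroxygermacr-1(10)-en-6-yl 4-hydroxy-3-methoxybenzoate (CNP0285693.1) | COc1cc(C(=O)O[C@H]2[C@H](C(C)C)[C@H](O)C/C(C)=C/CC[C@@]3(C)O[C@H]23)ccc1O | target

**Step count**
Total step count: 21.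
Longest linear sequence: 13 steps (1, 2, 4, 5, 6, 10, 11, 12, 13, 14, 15, 20, 21).

**Three steps most likely to fail, with fallbacks**

Step 13 (ring closure by sulfone alkylation). The risks are oligomerisation, SN2′ attack and the strain of the (E,E)-cyclodecadiene. The fallback closes the ring at C5–C6 instead and makes the C2–C3 bond between two molecules; it sets out from 9 (and uses 15) and comes back to the route at 20. DIBAL-H reduction of ester 9 gives the allylic alcohol F1, and NCS/PPh3 converts it into the allylic chloride F2. The lithio derivative of 15 (LiHMDS, THF–HMPA, −78 °C) is alkylated by F2 to the open-chain sulfone F3. Swern oxidation of its primary TES ether gives the iodo-aldehyde F4, and an intramolecular Nozaki–Hiyama–Kishi reaction (CrCl2, cat. NiCl2, DMSO/THF, 2 mM) closes the ring to 20.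

Step 14 (desulfonylation). The risk is that hydride enters at C5 instead of C3, moving the 4,5-alkene, or that the alkene geometry is lost. The fallback moves the sulfone to C2, where the π-allyl has one secondary terminus (C2) and one fully substituted terminus (C10), so hydride can only go to C2. It sets out from 9 (and uses 13) and comes back at 21. The allylic chloride F2, made from 9 through the allylic alcohol F1 as above, reacts with PhSO2Na in DMF to give the C2 sulfone F5. Swern oxidation of the primary TES ether gives the aldehyde F6, and Nozaki–Hiyama–Kishi coupling with iodo-alcohol 13 gives the diol F7. NCS/PPh3 at the primary allylic hydroxyl gives the chloride F8, LiHMDS at high dilution closes the ring to the C2-sulfonyl macrocycle F9, and PdCl2(dppp)/LiBHEt3 reduces it to 21.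

Step 10 (C6 configuration in the Nozaki–Hiyama–Kishi union). The risk is a poor Felkin ratio if the isopropyl group competes with the C8 chain as the large substituent. The fallback sets C6 by reagent control; it sets out from 16 obtained as a C6-epimer mixture and comes back at 16. Dess–Martin oxidation gives the enone F10, and reduction with (R)-Me-CBS and catecholborane (toluene, −78 °C, alkenyl as the large group) returns 16 as the 7R alcohol (germacrane C6). The sense of the CBS reagent is derived from the standard model and should be confirmed on a model enone.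

**Further compounds**
F1 | step 13 | (2E,5R,6S)-5-[(tert-butyldimethylsilyl)oxy]-3,7-dimethyl-6-{[(triethylsilyl)oxy]methyl}oct-2-en-1-ol | OC/C=C(\C)C[C@@H](O[Si](C)(C)C(C)(C)C)[C@H](CO[Si](CC)(CC)CC)C(C)C
F2 | step 13 | (2E,5R,6S)-5-[(tert-butyldimethylsilyl)oxy]-1-chloro-3,7-dimethyl-6-{[(triethylsilyl)oxy]methyl}oct-2-ene | ClC/C=C(\C)C[C@@H](O[Si](C)(C)C(C)(C)C)[C@H](CO[Si](CC)(CC)CC)C(C)C
F3 | step 13 | {[(1E,5E,8R,9S)-8-[(tert-butyldimethylsilyl)oxy]-1-iodo-2,6,10-trimethyl-9-{[(triethylsilyl)oxy]methyl}undeca-1,5-dien-3-yl]sulfonyl}benzene (C3 epimers) | I/C=C(\C)C(S(=O)(=O)c1ccccc1)C/C=C(\C)C[C@@H](O[Si](C)(C)C(C)(C)C)[C@H](CO[Si](CC)(CC)CC)C(C)C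
F4 | step 13 | (2R,3R,5E,9E)-3-[(tert-butyldimethylsilyl)oxy]-10-iodo-5,9-dimethyl-8-(phenylsulfonyl)-2-(propan-2-yl)deca-5,9-dienal (C8 epimers) | I/C=C(\C)C(S(=O)(=O)c1ccccc1)C/C=C(\C)C[C@@H](O[Si](C)(C)C(C)(C)C)[C@H](C=O)C(C)C
F5 | step 14 | {[(2E,5R,6S)-5-[(tert-butyldimethylsilyl)oxy]-3,7-dimethyl-6-{[(triethylsilyl)oxy]methyl}oct-2-en-1-yl]sulfonyl}benzene | O=S(=O)(c1ccccc1)C/C=C(\C)C[C@@H](O[Si](C)(C)C(C)(C)C)[C@H](CO[Si](CC)(CC)CC)C(C)C
F6 | step 14 | (2R,3R,5E)-3-[(tert-butyldimethylsilyl)oxy]-5-methyl-7-(phenylsulfonyl)-2-(propan-2-yl)hept-5-enal | O=S(=O)(c1ccccc1)C/C=C(\C)C[C@@H](O[Si](C)(C)C(C)(C)C)[C@H](C=O)C(C)C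
F7 | step 14 | (2E,4R,5S,6R,8E)-6-[(tert-butyldimethylsilyl)oxy]-2,8-dimethyl-10-(phenylsulfonyl)-5-(propan-2-yl)deca-2,8-diene-1,4-diol | O=S(=O)(c1ccccc1)C/C=C(\C)C[C@@H](O[Si](C)(C)C(C)(C)C)[C@H]([C@H](O)/C=C(\C)CO)C(C)C
F8 | step 14 | (2E,4R,5S,6R,8E)-6-[(tert-butyldimethylsilyl)oxy]-1-chloro-2,8-dimethyl-10-(phenylsulfonyl)-5-(propan-2-yl)deca-2,8-dien-4-ol | O=S(=O)(c1ccccc1)C/C=C(\C)C[C@@H](O[Si](C)(C)C(C)(C)C)[C@H]([C@H](O)/C=C(\C)CCl)C(C)C
F9 | step 14 | (1R,2E,6E,9R,10S)-9-[(tert-butyldimethylsilyl)oxy]-3,7-dimethyl-5-(phenylsulfonyl)-10-(propan-2-yl)cyclodeca-2,6-dien-1-ol (C5 epimers) | O=S(=O)(c1ccccc1)C2/C=C(\C)C[C@@H](O[Si](C)(C)C(C)(C)C)[C@@H](C(C)C)[C@H](O)/C=C(\C)C2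
F10 | step 10 | methyl (2E,5R,6R,8E)-5-[(tert-butyldimethylsilyl)oxy]-3,9-dimethyl-7-oxo-10-(phenylsulfonyl)-6-(propan-2-yl)deca-2,8-dienoate | COC(=O)/C=C(\C)C[C@@H](O[Si](C)(C)C(C)(C)C)[C@H](C(=O)/C=C(\C)CS(=O)(=O)c1ccccc1)C(C)C
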